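**Retrosynthetic overview**

Numbering (bicyclo[3.2.1]octane): C1 methyl bridgehead, C2–C3–C4 enolised triketone bridge (acyl on C3), C5 prenyl bridgehead, C6 CH2, C7 CH carrying the carbinol carbon C9, C8 bridging ketone. The strategy rests on one feature: the six-membered ring C8–C1–C2–C3–C4–C5 is a 4-acyl-3,5-dioxygenated phenol in oxidised form (C8 the phenol carbon, C1 and C5 its ortho carbons), and C6–C7 is a terminal alkene that bridges those two ortho carbons.
Key disconnection: C5–C6 and C1–C7, giving phenol 9 and 2-methylbut-3-en-2-ol 10, joined by oxidative dearomatisation and cationic (5+2) cycloaddition. The six-membered ring is the arene and comes first; the five-membered ring C1–C8–C5–C6–C7 and the stereocentres C1, C5 and C7 are made in that one step.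
Phenol 9 comes from 2-methylphloroglucinol 3 by Friedel–Crafts acylation with the chloride of (R)-2-methylbutanoic acid 1, allylation of the para hydroxyl, methylation of the two chelated hydroxyls and Claisen rearrangement.
After the key step: cross-metathesis (allyl to prenyl) and chloride demethylation of the vinylogous ester.

Key step: step 6

Assumption: either O-methyl group of cation 13 may be lost; the route is written for the C2 methyl ether 14, and its C4 regioisomer would converge on 16 through the same steps 7 and 8.

**Route**

Step 1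
Reactants: 1 (R)-2-methylbutanoic acid
Product: 2 (R)-2-methylbutanoyl chloride
Conditions: (COCl)2 (1.2 equiv), DMF (cat.), CH2Cl2, 0 °C → rt; concentrated cold, used crude
Reagents that add atoms: oxalyl chloride, O=C(Cl)C(=O)Cl
Why: Chlorination through the catalytic chloroiminium (Vilsmeier) species runs without base, so no ketene can form and the α-stereocentre of 1 should be carried over unchanged.

Step 2
Reactants: 2 (R)-2-methylbutanoyl chloride; 3 2-methylphloroglucinol (2-methylbenzene-1,3,5-triol)
Product: 4 (R)-2-methyl-1-(2,4,6-trihydroxy-3-methylphenyl)butan-1-one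
Conditions: AlCl3 (4 equiv), PhNO2/CH2Cl2, 0 °C → rt; ice, 1 M HCl
Reagents that add atoms: none
Why: Friedel–Crafts acylation of the electron-rich triol takes place at one of its two equivalent free ring carbons and stops there because the acyl group deactivates the ring; the stereocentre comes from 2 and should survive the base-free, low-temperature conditions.

Step 3
Reactants: 4 (R)-2-methyl-1-(2,4,6-trihydroxy-3-methylphenyl)butan-1-one; 5 allyl bromide
Product: 6 (R)-1-[4-(allyloxy)-2,6-dihydroxy-3-methylphenyl]-2-methylbutan-1-one
Conditions: K2CO3 (1.1 equiv), 5 (1.05 equiv), acetone, rt → 40 °C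
Reagents that add atoms: none
Why: Williamson etherification with one equivalent of base should select the hydroxyl para to the ketone, which is the most acidic one and the only one not tied up in a hydrogen bond to the carbonyl group.

Step 4
Reactants: 6 (R)-1-[4-(allyloxy)-2,6-dihydroxy-3-methylphenyl]-2-methylbutan-1-one
Product: 7 (R)-1-[4-(allyloxy)-2,6-dimethoxy-3-methylphenyl]-2-methylbutan-1-one
Conditions: Me2SO4 (3 equiv), K2CO3 (4 equiv), acetone, reflux
Reagents that add atoms: dimethyl sulfate, COS(=O)(=O)OC
Why: Williamson O-methylation with the hard electrophile dimethyl sulfate in refluxing acetone is the usual way to alkylate chelated ortho hydroxyls of aryl ketones and favours oxygen over ring-carbon methylation; the mild carbonate base should not touch the hindered α-stereocentre.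

Step 5
Reactants: 7 (R)-1-[4-(allyloxy)-2,6-dimethoxy-3-methylphenyl]-2-methylbutan-1-one
Product: 9 (R)-1-(3-allyl-4-hydroxy-2,6-dimethoxy-5-methylphenyl)-2-methylbutan-1-one, via 6-allylcyclohexa-2,4-dienone tautomer 8 (not isolated)
Conditions: PhNEt2, 190 °C, sealed tube, Ar
Reagents that add atoms: none
Why: Aromatic Claisen rearrangement ([3,3]-sigmatropic shift) carries the allyl group to the only unsubstituted ortho carbon and dienone 8 enolises to phenol 9, whereas migration to the methyl-bearing ortho carbon gives a dienone that cannot enolise and reverts; the amine solvent suppresses acid-catalysed cyclisation to a dihydrobenzofuran and enolisation of the ketone.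

Step 6
Reactants: 9 (R)-1-(3-allyl-4-hydroxy-2,6-dimethoxy-5-methylphenyl)-2-methylbutan-1-one; 10 2-methylbut-3-en-2-ol
Product: 14 (1S,5S,7S)-5-allyl-7-(2-hydroxypropan-2-yl)-2-methoxy-1-methyl-3-[(2R)-2-methylbutanoyl]bicyclo[3.2.1]oct-2-ene-4,8-dione, via aryloxy(acetoxy)phenyliodane 11 (not isolated), via phenoxonium acetate 12 (not isolated), via bicyclic 1,3-dimethoxyallyl cation 13 (not isolated)
Conditions: PhI(OAc)2 (1.2 equiv, added over 1 h), 10 (10 equiv), (CF3)2CHOH/CH2Cl2 (1:1), −20 → 0 °C; aq. NaHCO3; SiO2, then preparative HPLC (chiral stationary phase)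
Reagents that add atoms: none
Why: Proposed new method: ligand exchange of the phenol on trivalent iodine gives 11, and loss of PhI and acetate in the ionising, weakly nucleophilic medium gives the phenoxonium ion 12, a 2-oxidopentadienyl cation whose termini are the ortho carbons C1 and C5 and whose para carbon C3 is blocked by the acyl group; the CH2 terminus of 10 bonds to C5 and the carbinol-bearing CH then bonds to C1, the α-carbon of the resulting β-methoxy dienone, in an asynchronous suprafacial (5+2) cycloaddition, after which acetate removes one O-methyl group from the 1,3-dimethoxyallyl cation 13. The closest known reaction type is the cationic (5+2) cycloaddition of para-alkoxy phenoxonium ions or quinone monoketal cations with electron-rich alkenes to bicyclo[3.2.1]octenediones; the step is new because the para donor is missing (the two meta methoxy groups stabilise the cation only once the second bond forms) and because the alkene is monosubstituted and carries a free hydroxyl. The one ring closed is the five-membered ring C1–C8–C5–C6–C7, completed by a 5-exo attack of the enol-ether carbon C1 on the developing C7 cation from the face already occupied by C6. C1 and C5 are fixed relative to each other because the two-carbon unit bridges one face, and C7 by exo approach, which places the CMe2OH group outside the ring over the C8 oxygen (to which its hydroxyl can hydrogen-bond) instead of over the crowded C2–C4 face. The step needs orientation control (CH2 to C5) and preference for carbon–carbon bonding: the hindered C7 should prefer the methyl-bearing terminus and the CH2 the slightly more electrophilic allyl-bearing terminus, every ring carbon is substituted so that no adduct can rearomatise, attack by the tertiary alcohol, acetate or solvent at a fully substituted ortho carbon is hindered and expected to be reversible, and 10 is used in excess. Nothing in 9 differentiates its two faces, so adducts of both faces are expected side by side; they are diastereomers because of the fixed (R) centre, and the (1S,5S,7S) isomer 14 is isolated by preparative HPLC.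

Step 7
Reactants: 14 (1S,5S,7S)-5-allyl-7-(2-hydroxypropan-2-yl)-2-methoxy-1-methyl-3-[(2R)-2-methylbutanoyl]bicyclo[3.2.1]oct-2-ene-4,8-dione
Product: 15 (1S,5S,7S)-7-(2-hydroxypropan-2-yl)-2-methoxy-1-methyl-5-(3-methylbut-2-en-1-yl)-3-[(2R)-2-methylbutanoyl]bicyclo[3.2.1]oct-2-ene-4,8-dione
Conditions: 2-methylbut-2-ene (large excess), second-generation Grubbs catalyst (H2IMes)(PCy3)Cl2Ru=CHPh (5 mol %), CH2Cl2, 40 °C, sealed tube
Reagents that add atoms: 2-methylbut-2-ene, CC=C(C)C
Why: Olefin cross-metathesis of a terminal alkene with a large excess of 2-methylbut-2-ene is the standard allyl-to-prenyl exchange, the quaternary C5 next to the allyl group disfavours homodimerisation, and neither the tertiary alcohol nor the vinylogous ester interferes; no stereocentre is involved.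

Step 8
Reactants: 15 (1S,5S,7S)-7-(2-hydroxypropan-2-yl)-2-methoxy-1-methyl-5-(3-methylbut-2-en-1-yl)-3-[(2R)-2-methylbutanoyl]bicyclo[3.2.1]oct-2-ene-4,8-dione
Product: 16 (1S,5S,7S)-2-hydroxy-7-(2-hydroxypropan-2-yl)-1-methyl-5-(3-methylbut-2-en-1-yl)-3-[(2R)-2-methylbutanoyl]bicyclo[3.2.1]oct-2-ene-4,8-dione
Conditions: LiCl (10 equiv), DMSO, 110 °C; cold 1 M HCl work-up
Reagents that add atoms: none
Why: Krapcho-type SN2 demethylation: chloride attacks the O-methyl group of the acyl-activated vinylogous ester and releases the highly stabilised triketone enolate, protonated on work-up; the medium is not basic, so the γ-hydroxy ketone and the acyl α-centre should stay intact.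

**Compound list**

1 | (R)-2-methylbutanoic acid | CC[C@@H](C)C(=O)O | starting material
2 | (R)-2-methylbutanoyl chloride | CC[C@@H](C)C(=O)Cl | intermediate
3 | 2-methylphloroglucinol (2-methylbenzene-1,3,5-triol) | Cc1c(O)cc(O)cc1O | starting material
4 | (R)-2-methyl-1-(2,4,6-trihydroxy-3-methylphenyl)butan-1-one | CC[C@@H](C)C(=O)c1c(O)cc(O)c(C)c1O | intermediate
5 | allyl bromide (3-bromoprop-1-ene) | C=CCBr | starting material
6 | (R)-1-[4-(allyloxy)-2,6-dihydroxy-3-methylphenyl]-2-methylbutan-1-one | CC[C@@H](C)C(=O)c1c(O)cc(OCC=C)c(C)c1O | intermediate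
7 | (R)-1-[4-(allyloxy)-2,6-dimethoxy-3-methylphenyl]-2-methylbutan-1-one | CC[C@@H](C)C(=O)c1c(OC)cc(OCC=C)c(C)c1OC | intermediate
8 | 6-allyl-3,5-dimethoxy-2-methyl-4-[(2R)-2-methylbutanoyl]cyclohexa-2,4-dien-1-one (both C6 epimers) | CC[C@@H](C)C(=O)C1=C(OC)C(CC=C)C(=O)C(C)=C1OC | intermediate (not isolated)
9 | (R)-1-(3-allyl-4-hydroxy-2,6-dimethoxy-5-methylphenyl)-2-methylbutan-1-one | CC[C@@H](C)C(=O)c1c(OC)c(C)c(O)c(CC=C)c1OC | intermediate
10 | 2-methylbut-3-en-2-ol | C=CC(C)(C)O | starting material
11 | (R)-1-{3-allyl-4-[acetoxy(phenyl)iodanyloxy]-2,6-dimethoxy-5-methylphenyl}-2-methylbutan-1-one | CC[C@@H](C)C(=O)c1c(OC)c(C)c(OI(OC(C)=O)c2ccccc2)c(CC=C)c1OC | intermediate (not isolated)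
12 | 1-allyl-2,4-dimethoxy-5-methyl-3-[(2R)-2-methylbutanoyl]-6-oxocyclohexa-2,4-dien-1-ylium acetate (phenoxonium ion of 9) | CC[C@@H](C)C(=O)C1=C(OC)[C+](CC=C)C(=O)C(C)=C1OC.CC(=O)[O-] | intermediate (not isolated)
13 | bicyclic 1,3-dimethoxyallyl cation (acetate): 5-allyl-7-(2-hydroxypropan-2-yl)-2,4-dimethoxy-1-methyl-3-[(2R)-2-methylbutanoyl]-8-oxobicyclo[3.2.1]octenylium over C2–C3–C4, configured at C1, C5 and C7 as in 14 | COC1=C(C(=O)[C@H](C)CC)C(=[O+]C)[C@@]2(C)C(=O)[C@]1(CC=C)C[C@@H]2C(C)(C)O.CC(=O)[O-] | intermediate (not isolated)
14 | (1S,5S,7S)-5-allyl-7-(2-hydroxypropan-2-yl)-2-methoxy-1-methyl-3-[(2R)-2-methylbutanoyl]bicyclo[3.2.1]oct-2-ene-4,8-dione (C9 exo) | CC[C@@H](C)C(=O)C1=C(OC)[C@@]2(C)C(=O)[C@](CC=C)(C[C@@H]2C(C)(C)O)C1=O | intermediate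
15 | (1S,5S,7S)-7-(2-hydroxypropan-2-yl)-2-methoxy-1-methyl-5-(3-methylbut-2-en-1-yl)-3-[(2R)-2-methylbutanoyl]bicyclo[3.2.1]oct-2-ene-4,8-dione | CC[C@@H](C)C(=O)C1=C(OC)[C@@]2(C)C(=O)[C@](CC=C(C)C)(C[C@@H]2C(C)(C)O)C1=O | intermediate
16 | (1S,5S,7S)-2-hydroxy-7-(2-hydroxypropan-2-yl)-1-methyl-5-(3-methylbut-2-en-1-yl)-3-[(2R)-2-methylbutanoyl]bicyclo[3.2.1]oct-2-ene-4,8-dione (CNP0201042.1) | CC[C@@H](C)C(=O)C1=C(O)[C@@]2(C)C(=O)[C@](CC=C(C)C)(C[C@@H]2C(C)(C)O)C1=O | target

**Step count and risks**

Total step count: 8. Longest linear sequence: 8 steps (1 to 16).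

Steps most likely to fail:

1. Step 6 (proposed new method). The phenoxonium ion may be captured by acetate, the solvent or the hydroxyl of 10 faster than the weakly nucleophilic alkene forms a carbon–carbon bond. The alkene may also add in the reverse orientation, and there is no facial discrimination. The fallback uses known chemistry and builds the same five-membered ring by radical cyclisation; it sets out from 4 and comes back to the route at 16. Compound 4 is C-prenylated twice at its free ring carbon (prenyl bromide, aq. KOH, 0 °C) to give the dearomatised (R)-3,5-dihydroxy-4-methyl-2-(2-methylbutanoyl)-6,6-bis(3-methylbut-2-en-1-yl)cyclohexa-2,4-dien-1-one F1. Oxidation with Mn(OAc)3·2H2O (trivalent manganese) in AcOH under O2 should generate the C1-centred dicarbonyl radical, which closes 5-exo-trig onto one prenyl group (C1–C7). The tertiary C9 radical is trapped by dioxygen to give (1S,5S,7S)-7-(2-hydroperoxypropan-2-yl)-2-hydroxy-1-methyl-5-(3-methylbut-2-en-1-yl)-3-[(2R)-2-methylbutanoyl]bicyclo[3.2.1]oct-2-ene-4,8-dione F2 together with its stereoisomers. Reduction with PPh3 gives 16 after preparative HPLC. This sequence controls neither the face nor the exo position, so the C7 epimer and the diastereomers with the mirror-image bicycle have to be removed.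

2. Step 3. The ambident phloroglucinol anion may be allylated at the free ring carbon, or a second hydroxyl may be allylated. The fallback sets out from 4 and comes back at 6: Mitsunobu etherification with allyl alcohol (PPh3, diisopropyl azodicarboxylate, THF, 0 °C). It activates the alcohol as an alkoxyphosphonium ion under neutral conditions, alkylates phenols at oxygen, and engages only the non-chelated, most acidic para hydroxyl. It makes no new compound (F0).

3. Step 5. At 190 °C the α-stereocentre of the ketone may erode by thermal enolisation, or the allyl ether may cleave or cyclise instead of migrating cleanly. The fallback sets out from 7 and comes back at 9, and no stage exceeds 80 °C. The allyl group is removed (Pd(PPh3)4, zerovalent palladium, morpholine, THF, rt) to give (R)-1-(4-hydroxy-2,6-dimethoxy-3-methylphenyl)-2-methylbutan-1-one F3. Bromination at the only free ring position (N-bromosuccinimide, MeCN, 0 °C) gives (R)-1-(3-bromo-4-hydroxy-2,6-dimethoxy-5-methylphenyl)-2-methylbutan-1-one F4. Stille coupling with allyltributylstannane (Pd(PPh3)4, DMF, 80 °C) then installs the allyl group to give 9.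

**Further compounds**

F1 | step 6 | (R)-3,5-dihydroxy-4-methyl-2-(2-methylbutanoyl)-6,6-bis(3-methylbut-2-en-1-yl)cyclohexa-2,4-dien-1-one | CC[C@@H](C)C(=O)C1=C(O)C(C)=C(O)C(CC=C(C)C)(CC=C(C)C)C1=O
F2 | step 6 | (1S,5S,7S)-7-(2-hydroperoxypropan-2-yl)-2-hydroxy-1-methyl-5-(3-methylbut-2-en-1-yl)-3-[(2R)-2-methylbutanoyl]bicyclo[3.2.1]oct-2-ene-4,8-dione | CC[C@@H](C)C(=O)C1=C(O)[C@@]2(C)C(=O)[C@](CC=C(C)C)(C[C@@H]2C(C)(C)OO)C1=O
F0 | step 3 | none | none
F3 | step 5 | (R)-1-(4-hydroxy-2,6-dimethoxy-3-methylphenyl)-2-methylbutan-1-one | CC[C@@H](C)C(=O)c1c(OC)cc(O)c(C)c1OC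
F4 | step 5 | (R)-1-(3-bromo-4-hydroxy-2,6-dimethoxy-5-methylphenyl)-2-methylbutan-1-one | CC[C@@H](C)C(=O)c1c(OC)c(Br)c(O)c(C)c1OC
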